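The retrosynthesis cuts, in this order: O1–C6 of the dihydropyranone (back to an acyclic β-hydroxy ynone), C4–C5 (propynyl anion on a Weinreb amide), the C2–H bond (back to a 3-oxo ester) and C2–C3 (malonate half-ester acylated by the 24-carbon acid).
Forward, the chain is joined first (24-carbon acid plus a two-carbon malonate unit gives the 26-carbon β-keto ester), the ketone is reduced, the three-carbon alkyne unit is added, and the only ring, the 2,3-dihydro-4H-pyran-4-one, closes last through O1–C6.
The enabling feature is C2: the sole stereocentre is a carbinol carbon on O1, flanked by the C3 and C1' methylenes, with the C4 carbonyl two atoms away, so O1–C2–C3–C4 is a 3-hydroxyacyl unit. The distant C14'=C15' Z-olefin is inert to a nicotinamide hydride but a liability with hydrogenation catalysts.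
The (R) configuration at C2 comes from enantioface-selective hydride transfer by an NADPH-dependent ketoreductase. The Z-olefin is bought with nervonic acid and never touched, and the ring closure does not break the C2–O1 bond.
Key step: step 2

Numbering: ring O1, C2–C6; side chain C1'–C23'. Remark on the chemistry: the SMILES corresponds to (R) at C2, and the ketoreductase is assumed to be a commercial panel enzyme picked by screening on the β-keto ester for (R) delivery.

Step 1
Reactants: 1 nervonic acid [(Z)-tetracos-15-enoic acid]; 2 potassium ethyl malonate (KO2CCH2CO2Et)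
Product: 5 ethyl (Z)-3-oxohexacos-17-enoate, via nervonoyl imidazolide 3 (not isolated), via acylmalonate half-ester 4 (not isolated)
Conditions: 1,1'-carbonyldiimidazole (1.2 equiv), THF, rt; then added to 2 (2 equiv), MgCl2 (2.5 equiv), Et3N (3 equiv), MeCN, rt → 45 °C; 1 M aq. HCl
Reagents that add atoms: none
Why: Masamune–Brooks chain extension, in which the acyl imidazolide is C-acylated by the magnesium enolate of the malonate half-ester and the acylmalonate then loses CO2 to leave the β-keto ester, under near-neutral conditions that leave the Z-olefin alone.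

Step 2
Reactants: 5 ethyl (Z)-3-oxohexacos-17-enoate
Product: 6 ethyl (3R,17Z)-3-hydroxyhexacos-17-enoate
Conditions: (R)-selective NADPH-dependent ketoreductase (panel hit), NADP+ (cat.), D-glucose (1.5 equiv), glucose dehydrogenase, KH2PO4/K2HPO4 buffer (0.1 M, pH 7.0), DMSO (15% v/v), polysorbate 80 (1% w/v), 30 °C, pH-stat (1 M NaOH)
Reagents that add atoms: none
Why: In the enzyme–cofactor–substrate complex the C4 hydride of NADPH is transferred to the C3 carbonyl carbon of 5 (target C2) while the catalytic tyrosine, assisted by serine and lysine, protonates the carbonyl oxygen; glucose dehydrogenase returns NADP+ to NADPH at the expense of glucose, and hydrolysis of the gluconolactone makes the reduction irreversible. The closest known reaction type is the ketoreductase reduction of β-keto esters with cofactor recycling, mirrored in nature by the 3-oxoacyl reductase step of fatty acid biosynthesis, which also converts long-chain 3-oxoacyl units into (R)-3-hydroxyacyl units. No ring closes and no skeletal bond forms; the step makes only the C–H bond of the stereocentre. The (R) configuration is controlled by the enzyme pocket alone, which should hold the C4–C26 chain in its hydrophobic channel and the CH2CO2Et arm in the small pocket so that only one carbonyl face meets the nicotinamide ring; the enzyme is chosen from a panel for this sense of delivery. The step needs enantioface selectivity together with chemoselectivity for the ketone over the ester and the C17=C18 Z-olefin, and a nicotinamide hydride reduces neither esters nor isolated alkenes and cannot isomerise the double bond as a metal hydride might. DMSO and the surfactant keep the waxy substrate dispersed, and the neutral pH avoids hydrolysis and decarboxylation of the β-keto ester.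

Step 3
Reactants: 6 ethyl (3R,17Z)-3-hydroxyhexacos-17-enoate
Product: 7 (3R,17Z)-3-hydroxy-N-methoxy-N-methylhexacos-17-enamide
Conditions: MeNHOMe·HCl (2.5 equiv), iPrMgCl (6 equiv), THF, −20 → 0 °C; aq. NH4Cl
Reagents that add atoms: N,O-dimethylhydroxylamine hydrochloride, CNOC.Cl
Why: Direct Weinreb aminolysis of the ester by the chloromagnesium amide of N,O-dimethylhydroxylamine, in which one further equivalent of Grignard only converts the carbinol to its alkoxide and the low temperature should suppress β-elimination and retro-aldol cleavage, so C3 stays (R).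

Step 4
Reactants: 7 (3R,17Z)-3-hydroxy-N-methoxy-N-methylhexacos-17-enamide; 8 1-propynylmagnesium bromide (MeC≡CMgBr)
Product: 10 (6R,20Z)-6-hydroxynonacos-20-en-2-yn-4-one, via magnesium hemiaminal chelate 9 (not isolated)
Conditions: 8 (0.5 M in THF, 3.5 equiv), THF, 0 °C → rt; inverse quench into 1 M aq. HCl at 0 °C
Reagents that add atoms: none
Why: Weinreb ketone synthesis, in which the first equivalent of 8 deprotonates the hydroxyl, the next adds once to the amide, and the N-methoxy chelate 9 holds the adduct until the cold acidic quench releases the ynone and protonates the liberated amine so that it cannot add to the triple bond.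

Step 5
Reactants: 10 (6R,20Z)-6-hydroxynonacos-20-en-2-yn-4-one
Product: 11 (R)-6-methyl-2-[(Z)-tricos-14-en-1-yl]-2,3-dihydro-4H-pyran-4-one (target)
Conditions: Ph3PAuCl (5 mol%), AgOTf (5 mol%), CH2Cl2, rt
Reagents that add atoms: none
Why: Gold-catalysed cycloisomerisation (intramolecular hydroalkoxylation) of a β-hydroxy ynone, in which the cationic Ph3PAu+ fragment (monovalent gold) activates the triple bond, the hydroxyl oxygen adds anti at the methyl-bearing alkyne carbon in a 6-endo-dig closure of O1–C6 (also the conjugate position of the ynone), and protodeauration gives the vinylogous ester without touching the C2–O1 bond or the remote olefin.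

Compound list
1 | nervonic acid, (Z)-tetracos-15-enoic acid | CCCCCCCC/C=C\CCCCCCCCCCCCCC(=O)O | starting material
2 | potassium ethyl malonate (KO2CCH2CO2Et) | CCOC(=O)CC(=O)[O-].[K+] | starting material
3 | 1-[(Z)-tetracos-15-enoyl]imidazole (nervonoyl imidazolide) | CCCCCCCC/C=C\CCCCCCCCCCCCCC(=O)n1ccnc1 | intermediate
4 | (Z)-2-(ethoxycarbonyl)-3-oxohexacos-17-enoic acid, held as its magnesium chelate; C2 racemic and lost on decarboxylation | CCCCCCCC/C=C\CCCCCCCCCCCCCC(=O)C(C(=O)O)C(=O)OCC | intermediate
5 | ethyl (Z)-3-oxohexacos-17-enoate | CCCCCCCC/C=C\CCCCCCCCCCCCCC(=O)CC(=O)OCC | intermediate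
6 | ethyl (3R,17Z)-3-hydroxyhexacos-17-enoate | CCCCCCCC/C=C\CCCCCCCCCCCCC[C@@H](O)CC(=O)OCC | intermediate
7 | (3R,17Z)-3-hydroxy-N-methoxy-N-methylhexacos-17-enamide | CCCCCCCC/C=C\CCCCCCCCCCCCC[C@@H](O)CC(=O)N(C)OC | intermediate
8 | 1-propynylmagnesium bromide (MeC≡CMgBr) | CC#C[Mg]Br | starting material
9 | bis(bromomagnesium) alkoxide of (6R,20Z)-4-[methoxy(methyl)amino]nonacos-20-en-2-yne-4,6-diol; C4 unassigned, it becomes the carbonyl carbon on quench | CCCCCCCC/C=C\CCCCCCCCCCCCC[C@@H](O[Mg]Br)CC(O[Mg]Br)(C#CC)N(C)OC | intermediate
10 | (6R,20Z)-6-hydroxynonacos-20-en-2-yn-4-one | CCCCCCCC/C=C\CCCCCCCCCCCCC[C@@H](O)CC(=O)C#CC | intermediate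
11 | (R)-6-methyl-2-[(Z)-tricos-14-en-1-yl]-2,3-dihydro-4H-pyran-4-one | CCCCCCCC/C=C\CCCCCCCCCCCCC[C@@H]1CC(=O)C=C(C)O1 | target

Total step count: 5. Longest linear sequence: 5 steps (1 → 11).

Steps most likely to fail

Step 2. The waxy, water-insoluble 26-carbon keto ester may not reach the active site, so that conversion stalls, or no panel enzyme may deliver hydride to the required face with high selectivity. The fallback sets the same stereocentre by an auxiliary-controlled acetate aldol that forms the C2–C3 bond of the ester instead; it sets out from 1 and comes back at 6. LiAlH4 (THF, 0 °C → rt) should reduce 1 to (Z)-tetracos-15-en-1-ol F1, and Dess–Martin periodinane (CH2Cl2, NaHCO3) should oxidise it to (Z)-tetracos-15-enal F2. The dianion of commercial (S)-2-hydroxy-1,2,2-triphenylethyl acetate (LiN(iPr)2, THF; MgBr2; −78 °C or colder) is expected to add to F2 to give the (S)-2-hydroxy-1,2,2-triphenylethyl ester of (3R,17Z)-3-hydroxyhexacos-17-enoic acid F3, which recrystallisation should upgrade. NaOEt in EtOH (0 °C) should then transesterify F3 to 6, with recovery of the triphenylethanediol.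

Step 4. The substrate enters as a sparingly soluble, aggregated magnesium alkoxide, so acyl substitution may stay incomplete or be accompanied by β-elimination along the alkoxide-bearing chain. The fallback masks the carbinol before the organometallic step; it sets out from 7 and comes back at 10. Et3SiCl and imidazole (DMF, 0 °C) should give the triethylsilyl ether F4. Addition of 8 (1.5 equiv, THF, 0 °C) should give the bromomagnesium hemiaminal F5, which the cold acidic quench converts to the silyl-protected ynone F6. HF·pyridine (THF, 0 °C) then removes the silyl group to give 10.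

Step 5. Traces of triflic acid from the silver salt may dehydrate the β-hydroxy ketone or hydrate the triple bond faster than the ring closes, and may erode the configuration through reversible ring opening. The fallback replaces π-acid activation by a metal-free addition–elimination; it sets out from 10 and comes back at 11. Et2NH (EtOH, rt) should add in conjugate fashion to give the enaminone F7. Brief exposure to CF3CO2H in CH2Cl2 at 0 °C should then close the ring by attack of the hydroxyl on the protonated vinylogous amide, with loss of diethylamine.

Further compounds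
F1 | step 2 | (Z)-tetracos-15-en-1-ol | CCCCCCCC/C=C\CCCCCCCCCCCCCCO
F2 | step 2 | (Z)-tetracos-15-enal | CCCCCCCC/C=C\CCCCCCCCCCCCCC=O
F3 | step 2 | (S)-2-hydroxy-1,2,2-triphenylethyl (3R,17Z)-3-hydroxyhexacos-17-enoate | CCCCCCCC/C=C\CCCCCCCCCCCCC[C@@H](O)CC(=O)O[C@@H](c1ccccc1)C(O)(c1ccccc1)c1ccccc1
F4 | step 4 | (3R,17Z)-N-methoxy-N-methyl-3-[(triethylsilyl)oxy]hexacos-17-enamide | CCCCCCCC/C=C\CCCCCCCCCCCCC[C@@H](O[Si](CC)(CC)CC)CC(=O)N(C)OC
F5 | step 4 | bromomagnesium alkoxide of (6R,20Z)-4-[methoxy(methyl)amino]-6-[(triethylsilyl)oxy]nonacos-20-en-2-yn-4-ol | CCCCCCCC/C=C\CCCCCCCCCCCCC[C@@H](O[Si](CC)(CC)CC)CC(O[Mg]Br)(C#CC)N(C)OC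
F6 | step 4 | (6R,20Z)-6-[(triethylsilyl)oxy]nonacos-20-en-2-yn-4-one | CCCCCCCC/C=C\CCCCCCCCCCCCC[C@@H](O[Si](CC)(CC)CC)CC(=O)C#CC
F7 | step 5 | (2E,6R,20Z)-2-(diethylamino)-6-hydroxynonacosa-2,20-dien-4-one | CCCCCCCC/C=C\CCCCCCCCCCCCC[C@@H](O)CC(=O)/C=C(\C)N(CC)CC
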